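**Retrosynthetic overview**
1. 19 ⇒ acyclic allenyl enal 18 + CO. One [2+2+1] cyclocarbonylation makes C6–C7, C11–C12 and C12–O, so the ten-membered carbocycle and the α-methylene lactone close together in the last step; no ring exists before it.
2. 18 ⇒ Z-enal 11 + allenylboronate 12 + CH2O. Catalytic asymmetric propargylation sets C9; alkyne-to-allene homologation, acetylation and acetal hydrolysis follow.
3. 11 ⇒ diene 5 + vinyl iodide 8 (C1–C2 bond by hydroboration and B-alkyl Suzuki coupling).
4. 5 and 8 ⇒ propargyl alcohol 1. Two copper-catalysed anti-carbomagnesiations fix both trisubstituted olefin geometries.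

Assumption: the SMILES is read as the (6R,7R,9S) isomer with a cis-fused 12,6-lactone, a ring-cis C1=C10 bond and a C4=C5 bond on which C6 and C15 are cis; atom labels follow germacrane numbering (C1–C10 ring, C11–C13 lactone, C14 methyl, C15 CH2O).

**Step 1**
Reactants: 1 prop-2-yn-1-ol; 2 vinylmagnesium bromide
Product: 5 (2Z)-4,4-diethoxy-2-ethenylbut-2-en-1-yl 3-methylbutanoate, via vinyl oxamagnesacycle 3 (not isolated), via bromomagnesium alkoxide 4 (not isolated)
Conditions: 2 (2.5 equiv), CuI (10 mol %), THF, 0 °C to rt; PhOCH(OEt)2 (2 equiv), rt; (iPrCH2CO)2O (3 equiv), DMAP (cat.), 0 °C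
Reagents that add atoms: diethyl phenyl orthoformate, CCOC(OCC)Oc1ccccc1; 3-methylbutanoic anhydride, CC(C)CC(=O)OC(=O)CC(C)C
Why: Copper-catalysed anti-carbomagnesiation of propargyl alcohol puts vinyl on the internal carbon and magnesium cis to CH2O in a five-membered chelate, so Bodroux–Chichibabin-type capture by the orthoformate places the acetal carbon C6 cis to C15 as the target needs, and the alkoxide is acylated in the flask before the cis hydroxy acetal can cyclise.

**Step 2**
Reactants: 1 prop-2-yn-1-ol; 6 methylmagnesium bromide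
Product: 8 (2Z)-3-iodo-2-methylprop-2-en-1-ol, via methyl oxamagnesacycle 7 (not isolated)
Conditions: 6 (2.5 equiv), CuI (10 mol %), THF–Et2O, rt; I2, −20 °C
Reagents that add atoms: iodine, II
Why: The same anti-carbomagnesiation followed by iodinolysis with retention gives the vinyl iodide with iodine cis to CH2OH, which later becomes the ring-cis C1=C10 olefin.

**Step 3**
Reactants: 5 (2Z)-4,4-diethoxy-2-ethenylbut-2-en-1-yl 3-methylbutanoate; 8 (2Z)-3-iodo-2-methylprop-2-en-1-ol
Product: 10 (2Z,6Z)-8,8-diethoxy-2-methyl-6-[(3-methylbutanoyloxy)methyl]octa-2,6-dien-1-ol, via alkylborane 9 (not isolated)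
Conditions: 9-BBN (0.5 M in THF, 1.1 equiv), 0 °C to rt; then 8, Pd(dppf)Cl2 (5 mol %), AsPh3 (10 mol %), Cs2CO3 (3 equiv), DMF–H2O, rt
Reagents that add atoms: none
Why: 9-BBN adds anti-Markovnikov only to the terminal vinyl group (the trisubstituted, acceptor-flanked olefin and the ester are inert), and the B-alkyl Suzuki–Miyaura coupling proceeds with retention at the vinyl iodide, giving the Z-trisubstituted C1=C10 olefin.

**Step 4**
Reactants: 10 (2Z,6Z)-8,8-diethoxy-2-methyl-6-[(3-methylbutanoyloxy)methyl]octa-2,6-dien-1-ol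
Product: 11 (2Z,6Z)-8,8-diethoxy-2-methyl-6-[(3-methylbutanoyloxy)methyl]octa-2,6-dienal
Conditions: Dess–Martin periodinane (1.3 equiv), pyridine (3 equiv), CH2Cl2, 0 °C; used crude
Reagents that add atoms: none
Why: Buffered Dess–Martin oxidation of the only free (allylic) alcohol gives the Z-enal without acid or strong base, so the Z geometry and the acetal are kept.

**Step 5**
Reactants: 11 (2Z,6Z)-8,8-diethoxy-2-methyl-6-[(3-methylbutanoyloxy)methyl]octa-2,6-dienal; 12 allenylboronic acid pinacol ester
Product: 14 (4S,5Z,9Z)-11,11-diethoxy-4-hydroxy-5-methyl-9-[(3-methylbutanoyloxy)methyl]undeca-5,9-dien-1-yne, via pinacol borate 13 (not isolated)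
Conditions: 12 (1.5 equiv), (S)-TRIP [(S)-3,3'-bis(2,4,6-triisopropylphenyl)-1,1'-binaphthyl-2,2'-diyl hydrogen phosphate] (10 mol %), 4 Å MS, toluene, −20 °C; aq. NaHCO3
Reagents that add atoms: none
Why: Chiral-phosphoric-acid-catalysed propargylboration goes through a closed six-membered SE2' transition state in which the catalyst binds the boronate oxygen and the formyl hydrogen, so one aldehyde face is attacked and C9 is set as S; the (S)-catalyst is chosen by analogy with aryl and alkenyl aldehydes and the sense is to be confirmed by Mosher analysis.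

**Step 6**
Reactants: 14 (4S,5Z,9Z)-11,11-diethoxy-4-hydroxy-5-methyl-9-[(3-methylbutanoyloxy)methyl]undeca-5,9-dien-1-yne
Product: 16 (5S,6Z,10Z)-12,12-diethoxy-5-hydroxy-6-methyl-10-[(3-methylbutanoyloxy)methyl]dodeca-1,2,6,10-tetraene, via propargylic amine 15 (not isolated)
Conditions: (CH2O)n (2.5 equiv), Cy2NH (1.8 equiv), CuI (0.5 equiv), 1,4-dioxane, reflux
Reagents that add atoms: formaldehyde (from paraformaldehyde), C=O
Why: Crabbé homologation: the Mannich base of the terminal alkyne undergoes copper-mediated hydride transfer and loss of imine to give the terminal allene; free homopropargylic alcohols, esters and acetals tolerate it and C9 is untouched.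

**Step 7**
Reactants: 16 (5S,6Z,10Z)-12,12-diethoxy-5-hydroxy-6-methyl-10-[(3-methylbutanoyloxy)methyl]dodeca-1,2,6,10-tetraene
Product: 17 (5S,6Z,10Z)-5-acetoxy-12,12-diethoxy-6-methyl-10-[(3-methylbutanoyloxy)methyl]dodeca-1,2,6,10-tetraene
Conditions: Ac2O, pyridine, DMAP (cat.), CH2Cl2, 0 °C to rt
Reagents that add atoms: acetic anhydride, CC(=O)OC(C)=O
Why: Standard O-acylation with retention at C9; the acetate also blocks the homoallenyl alcohol, which would otherwise cyclocarbonylate by itself in step 9.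

**Step 8**
Reactants: 17 (5S,6Z,10Z)-5-acetoxy-12,12-diethoxy-6-methyl-10-[(3-methylbutanoyloxy)methyl]dodeca-1,2,6,10-tetraene
Product: 18 (2Z,6Z,8S)-8-acetoxy-7-methyl-3-[(3-methylbutanoyloxy)methyl]dodeca-2,6,10,11-tetraenal
Conditions: PPTS (20 mol %), acetone–H2O (10:1), rt
Reagents that add atoms: water, O
Why: An enal diethyl acetal hydrolyses through an allyl-stabilised oxocarbenium ion under acid mild enough to leave the allene, both esters and the olefin geometries intact.

**Step 9**
Reactants: 18 (2Z,6Z,8S)-8-acetoxy-7-methyl-3-[(3-methylbutanoyloxy)methyl]dodeca-2,6,10,11-tetraenal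
Product: 19 [(3aR,5S,6Z,10Z,11aR)-5-acetyloxy-6-methyl-3-methylidene-2-oxo-2,3,3a,4,5,8,9,11a-octahydrocyclodeca[b]furan-10-yl]methyl 3-methylbutanoate
Conditions: Ru3(CO)12 (10 mol %), CO (20 atm), 1,4-dioxane (0.002 M), 120 °C
Reagents that add atoms: carbon monoxide, [C-]#[O+]
Why: Proposed new method: a ten-membered-ring version of the hetero-Pauson–Khand [2+2+1] cyclocarbonylation of tethered allenyl aldehydes, which is known with Ru3(CO)12 for five- and six-membered carbocycles and always gives cis-fused α-methylene-γ-butyrolactones. A zerovalent ruthenium carbonyl fragment binds the internal allene π bond and the aldehyde, oxidative cyclisation forms C6–C7, CO inserts and C–O reductive elimination releases the lactone, so both rings close in one event; closure is helped by the Z olefin and the planar enal, which stiffen the chain, and by high dilution. Bond formation on one face of the metallacycle should give the cis fusion, and the C9 acetate, kept 1,3-anti to C7–C11 to avoid a syn-pentane contact with the metal-bound allene, is expected to relay 9S to 6R,7R. This diastereocontrol is a prediction, not precedent.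

**Compound list**
1 | prop-2-yn-1-ol (propargyl alcohol) | C#CCO | starting material
2 | vinylmagnesium bromide | C=C[Mg]Br | starting material
3 | 4-ethenyl-2,5-dihydro-1,2-oxamagnesole (vinyl oxamagnesacycle, Mg cis to CH2O) | C=CC1=C[Mg]OC1 | intermediate
4 | bromomagnesium (2Z)-4,4-diethoxy-2-ethenylbut-2-en-1-olate | CCOC(OCC)/C=C(\CO[Mg]Br)C=C | intermediate
5 | (2Z)-4,4-diethoxy-2-ethenylbut-2-en-1-yl 3-methylbutanoate | CCOC(OCC)/C=C(\COC(=O)CC(C)C)C=C | intermediate
6 | methylmagnesium bromide | C[Mg]Br | starting material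
7 | 4-methyl-2,5-dihydro-1,2-oxamagnesole (methyl oxamagnesacycle) | CC1=C[Mg]OC1 | intermediate
8 | (2Z)-3-iodo-2-methylprop-2-en-1-ol | OC/C(C)=C\I | intermediate
9 | (2Z)-2-[2-(9-borabicyclo[3.3.1]nonan-9-yl)ethyl]-4,4-diethoxybut-2-en-1-yl 3-methylbutanoate | CCOC(OCC)/C=C(\COC(=O)CC(C)C)CCB1C2CCCC1CCC2 | intermediate
10 | (2Z,6Z)-8,8-diethoxy-2-methyl-6-[(3-methylbutanoyloxy)methyl]octa-2,6-dien-1-ol | CCOC(OCC)/C=C(\COC(=O)CC(C)C)CC/C=C(/C)CO | intermediate
11 | (2Z,6Z)-8,8-diethoxy-2-methyl-6-[(3-methylbutanoyloxy)methyl]octa-2,6-dienal | CCOC(OCC)/C=C(\COC(=O)CC(C)C)CC/C=C(/C)C=O | intermediate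
12 | allenylboronic acid pinacol ester (4,4,5,5-tetramethyl-2-propa-1,2-dienyl-1,3,2-dioxaborolane) | CC1(C)OB(C=C=C)OC1(C)C | starting material
13 | O-pinacolboryl ether of 14 | CCOC(OCC)/C=C(\COC(=O)CC(C)C)CC/C=C(/C)[C@@H](OB1OC(C)(C)C(C)(C)O1)CC#C | intermediate
14 | (4S,5Z,9Z)-11,11-diethoxy-4-hydroxy-5-methyl-9-[(3-methylbutanoyloxy)methyl]undeca-5,9-dien-1-yne | CCOC(OCC)/C=C(\COC(=O)CC(C)C)CC/C=C(/C)[C@@H](O)CC#C | intermediate
15 | N,N-dicyclohexyl propargylic amine (Mannich base of 14 at the alkyne terminus) | CCOC(OCC)/C=C(\COC(=O)CC(C)C)CC/C=C(/C)[C@@H](O)CC#CCN(C1CCCCC1)C1CCCCC1 | intermediate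
16 | (5S,6Z,10Z)-12,12-diethoxy-5-hydroxy-6-methyl-10-[(3-methylbutanoyloxy)methyl]dodeca-1,2,6,10-tetraene | CCOC(OCC)/C=C(\COC(=O)CC(C)C)CC/C=C(/C)[C@@H](O)CC=C=C | intermediate
17 | (5S,6Z,10Z)-5-acetoxy-12,12-diethoxy-6-methyl-10-[(3-methylbutanoyloxy)methyl]dodeca-1,2,6,10-tetraene | CCOC(OCC)/C=C(\COC(=O)CC(C)C)CC/C=C(/C)[C@@H](OC(C)=O)CC=C=C | intermediate
18 | (2Z,6Z,8S)-8-acetoxy-7-methyl-3-[(3-methylbutanoyloxy)methyl]dodeca-2,6,10,11-tetraenal | O=C/C=C(\COC(=O)CC(C)C)CC/C=C(/C)[C@@H](OC(C)=O)CC=C=C | intermediate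
19 | [(3aR,5S,6Z,10Z,11aR)-5-acetyloxy-6-methyl-3-methylidene-2-oxo-2,3,3a,4,5,8,9,11a-octahydrocyclodeca[b]furan-10-yl]methyl 3-methylbutanoate (CNP0398030.1) | C=C1C(=O)O[C@@H]2/C=C(\COC(=O)CC(C)C)CC/C=C(/C)[C@@H](OC(C)=O)C[C@H]12 | target

**Totals**
Total step count: 9. Longest linear sequence: 8 (steps 1, 3, 4, 5, 6, 7, 8, 9); step 2 is the side branch.

**Three steps most likely to fail**

Step 9. A ten-membered ring has not been closed this way. The cis fusion and the C9-to-C6/C7 relay are predictions. The two allylic esters could ionise on the low-valent metal, and the enal could isomerise at 120 °C. The fallback sets out from 18 and returns at 19. Copper-catalysed borylative cyclisation (CuCl, 1,2-bis(diphenylphosphino)benzene, NaOtBu cat., B2pin2, THF, 0.002 M) adds Cu–B across the allene; the resulting 2-boryl allylcopper adds to the aldehyde through a chair transition state. After work-up this gives the ten-membered syn homoallylic alcohol carrying a 1-(pinacolboryl)ethenyl group at C7, F1. Oxidative carbonylation with Pd(OAc)2, p-benzoquinone and CO (1 atm) in THF then closes the lactone to 19, so ring closure and lactonisation become separate operations.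

Step 1. The chelated alkenylmagnesium may react sluggishly with the orthoformate, and the cis hydroxy acetal may cyclise before acylation. The fallback sets out from 1 and returns at 5. The same carbomagnesiation is quenched with iodine to give (2Z)-2-ethenyl-3-iodoprop-2-en-1-ol F2. Acylation with 3-methylbutanoyl chloride and pyridine gives the iodo ester F3. C6 is then introduced by Pd(PPh3)4-catalysed formylation (CO, Bu3SnH, toluene, 50 °C) to give the enal F4, and acetalisation (HC(OEt)3, EtOH, PPTS) gives 5.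

Step 5. The Z-enal 11 may isomerise, and the hindered α-methyl enal may give low ee. The fallback sets out from 11 and returns at 14. Zinc-mediated Barbier propargylation (propargyl bromide, Zn, THF–aq. NH4Cl, 0 °C) gives the racemic alcohol F5. Kinetic resolution with Burkholderia cepacia lipase and vinyl acetate acetylates the R enantiomer to the acetate F6 and leaves the S alcohol 14.

**Further compounds**
F1 | step 9 | 9-acetoxy-6-hydroxy-10-methyl-7-[1-(pinacolboryl)ethenyl]cyclodeca-1(10),4-dien-4-ylmethyl 3-methylbutanoate (germacrane numbering, configuration at C6, C7, C9 as in 19) | O[C@@H]1/C=C(\COC(=O)CC(C)C)CC/C=C(/C)[C@@H](OC(C)=O)C[C@@H]1C(=C)B2OC(C)(C)C(C)(C)O2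
F2 | step 1 | (2Z)-2-ethenyl-3-iodoprop-2-en-1-ol | OC/C(C=C)=C\I
F3 | step 1 | (2Z)-2-ethenyl-3-iodoprop-2-en-1-yl 3-methylbutanoate | CC(C)CC(=O)OC/C(C=C)=C\I
F4 | step 1 | (2Z)-2-ethenyl-4-oxobut-2-en-1-yl 3-methylbutanoate | O=C/C=C(\COC(=O)CC(C)C)C=C
F5 | step 5 | racemic (5Z,9Z)-11,11-diethoxy-4-hydroxy-5-methyl-9-[(3-methylbutanoyloxy)methyl]undeca-5,9-dien-1-yne | CCOC(OCC)/C=C(\COC(=O)CC(C)C)CC/C=C(/C)C(O)CC#C
F6 | step 5 | (4R,5Z,9Z)-4-acetoxy-11,11-diethoxy-5-methyl-9-[(3-methylbutanoyloxy)methyl]undeca-5,9-dien-1-yne | CCOC(OCC)/C=C(\COC(=O)CC(C)C)CC/C=C(/C)[C@H](OC(C)=O)CC#C
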